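**Retrosynthetic overview**
- The strategy rests on ring C, a pentasubstituted resorcinol: oxygen on C3' and C5', hydrogen on C4', prenyl on C2' and C6', and the benzofuran-2-yl group on C1'. The five carbons C2'–C6' are read as a 1,3-diketone chain whose two outer α-carbons are both bonded to C1', the former carboxyl carbon of a benzofuran-2-carboxylic ester.
- Ring C is opened at C1'–C6' (intramolecular aldol, dehydration, aromatization of an acyclic 1-aryl-1,3,5-triketone) and then at C1'–C2' (Claisen acylation of a β-diketone dianion by the ester).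
- The symmetric diketone comes from acetylacetone by two terminal dianion prenylations, so both prenyl groups sit on sp3 carbons before ring C exists. The ester comes from 2,4-dihydroxybenzaldehyde (4-O-MOM) and methyl bromoacetate.
- Ring order: ring A is bought, furan ring B is closed in step 4, resorcinol ring C is closed last in step 6, and the MOM group is removed at the end.

Key step: step 6

Remark: the di- and triketones are drawn as keto forms although they are largely enolized; the stereocenters of 11, 14, 15 and 16 form as mixtures and vanish on dehydration or aromatization, and the target has no stereo-element.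

**Step 1**
Reactants: 1 acetylacetone (pentane-2,4-dione); 2 prenyl bromide (1-bromo-3-methylbut-2-ene)
Product: 4 8-methylnon-7-ene-2,4-dione, via dilithium dianion of acetylacetone 3 (not isolated)
Conditions: LiN(i-Pr)2 (2.1 equiv), THF, 0 °C; then 2 (1.0 equiv), 0 °C to rt; 1 M HCl, 0 °C
Reagents that add atoms: none
Why: γ-alkylation of a 1,3-diketone dianion, in which the terminal carbanion is far more nucleophilic than the stabilized central enolate, so the allylic bromide should be taken up at the methyl carbon only.

**Step 2**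
Reactants: 4 8-methylnon-7-ene-2,4-dione; 2 prenyl bromide
Product: 6 2,12-dimethyltrideca-2,11-diene-6,8-dione, via dilithium dianion of the monoprenyl diketone 5 (not isolated)
Conditions: LiN(i-Pr)2 (2.1 equiv), THF, −78 to 0 °C; then 2 (1.05 equiv), 0 °C to rt; 1 M HCl, 0 °C
Reagents that add atoms: none
Why: a second dianion γ-alkylation, in which the monoenolate should lose its second proton from the remaining methyl faster than from the already substituted methylene, so the new prenyl group ends up on the other terminus.

**Step 3**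
Reactants: 7 2,4-dihydroxybenzaldehyde
Product: 8 2-hydroxy-4-(methoxymethoxy)benzaldehyde
Conditions: MOMCl (1.1 equiv), K2CO3, acetone, 0 °C to rt
Reagents that add atoms: chloromethyl methyl ether (MOMCl), COCCl
Why: Williamson-type O-alkylation that should select the 4-hydroxyl, because the 2-hydroxyl is held in a hydrogen bond to the formyl oxygen and is the poorer nucleophile.

**Step 4**
Reactants: 8 2-hydroxy-4-(methoxymethoxy)benzaldehyde; 9 methyl bromoacetate
Product: 12 methyl 6-(methoxymethoxy)-1-benzofuran-2-carboxylate, via aryloxyacetate ether 10 (not isolated), via hydroxydihydrobenzofuran ester 11 (not isolated)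
Conditions: K2CO3 (2.5 equiv), DMF, rt then 100 °C
Reagents that add atoms: none
Why: Williamson O-alkylation of the phenol followed by intramolecular aldol condensation of the ester α-carbon onto the ortho formyl group and dehydration to the aromatic furan (Rap–Stoermer-type benzofuran synthesis), which places the MOM ether at C6.

**Step 5**
Reactants: 6 2,12-dimethyltrideca-2,11-diene-6,8-dione; 12 methyl 6-(methoxymethoxy)-1-benzofuran-2-carboxylate
Product: 14 1-[6-(methoxymethoxy)-1-benzofuran-2-yl]-9-methyl-2-(3-methylbut-2-en-1-yl)dec-8-ene-1,3,5-trione, via dilithium dianion of the symmetric diketone 13 (not isolated)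
Conditions: 6 (2.2 equiv), LiN(i-Pr)2 (4.4 equiv), THF, −78 to 0 °C; then 12 (1.0 equiv), −78 °C to rt; AcOH quench
Reagents that add atoms: none
Why: Claisen acylation of a 1,3-diketone dianion at its outer carbanion by a non-enolizable heteroaryl ester, in which the second equivalent of dianion (rather than free amide base, which could attack the ester or metalate C3 of the benzofuran) deprotonates the more acidic triketone as it forms and so prevents a second addition.

**Step 6**
Reactants: 14 1-[6-(methoxymethoxy)-1-benzofuran-2-yl]-9-methyl-2-(3-methylbut-2-en-1-yl)dec-8-ene-1,3,5-trione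
Product: 17 5-[6-(methoxymethoxy)-1-benzofuran-2-yl]-4,6-bis(3-methylbut-2-en-1-yl)benzene-1,3-diol, via cyclic aldol adduct 15 (not isolated), via cyclohexenedione 16 (not isolated)
Conditions: KOH (2 M aq), MeOH, argon, rt to 50 °C; then AcOH to pH 6
Reagents that add atoms: none
Why: With the C3–C5 diketone held as its enolate, the outer C6 methylene is deprotonated reversibly and its carbanion adds to the C1 heteroaryl ketone carbonyl, forming the C1'–C6' bond of aldol 15, which loses water to enedione 16 and tautomerizes irreversibly to resorcinol 17. The closest known reaction type is the base-mediated aldol cyclization and aromatization of acyclic 1,3,5-tricarbonyl compounds to resorcinols (heptane-2,4,6-trione to orcinol; 7-aryl-3,5,7-trioxo acids to 6-arylresorcylic acids, where an aroyl carbonyl is the acceptor). Ring C closes in a 6-(enolendo)-exo-trig mode, with the C5=C6 enolate inside the new ring and the C1 carbonyl oxygen outside it, which is a favoured closure. No stereocenter is set, since the methine carbons of 14, 15 and 16 all become aromatic carbons. The step needs C-cyclization from C6 to C1 in preference to O-cyclization to a 4-pyranone and to retro-Claisen cleavage of the α-branched C1–C2–C3 unit; the chain allows only this one six-membered carbocyclic aldol (every other carbanion–carbonyl pairing would give a four-membered ring), hydroxide rather than acid reopens any pyranone to the same triketone, and aromatization is the only irreversible exit. Because C2' and C6' already carry their prenyl groups and C4' is the former central methylene, no ring position needs C-alkylation afterwards.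

**Step 7**
Reactants: 17 5-[6-(methoxymethoxy)-1-benzofuran-2-yl]-4,6-bis(3-methylbut-2-en-1-yl)benzene-1,3-diol
Product: 18 mulberrofuran V, 5-(6-hydroxy-1-benzofuran-2-yl)-4,6-bis(3-methylbut-2-en-1-yl)benzene-1,3-diol
Conditions: conc. HCl (cat.), MeOH, 0 °C to rt, argon
Reagents that add atoms: none
Why: acid-catalysed acetal exchange of the aryl MOM ether with methanol, which at low acid strength and temperature should be faster than protonation of the trisubstituted alkenes that would lead the neighbouring phenols into chromans.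

**Compound list**
1 | acetylacetone (pentane-2,4-dione) | CC(=O)CC(C)=O | starting material
2 | prenyl bromide (1-bromo-3-methylbut-2-ene) | CC(C)=CCBr | starting material
3 | dilithium dianion of acetylacetone (bis-enolate, deprotonated at C1 and C3) | [Li+].[Li+].C=C([O-])C=C(C)[O-] | intermediate
4 | 8-methylnon-7-ene-2,4-dione | CC(=O)CC(=O)CCC=C(C)C | intermediate
5 | dilithium dianion of 8-methylnon-7-ene-2,4-dione (deprotonated at C1 and C3) | [Li+].[Li+].C=C([O-])C=C([O-])CCC=C(C)C | intermediate
6 | 2,12-dimethyltrideca-2,11-diene-6,8-dione | CC(C)=CCCC(=O)CC(=O)CCC=C(C)C | intermediate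
7 | 2,4-dihydroxybenzaldehyde | O=Cc1ccc(O)cc1O | starting material
8 | 2-hydroxy-4-(methoxymethoxy)benzaldehyde | COCOc1ccc(C=O)c(O)c1 | intermediate
9 | methyl bromoacetate | COC(=O)CBr | starting material
10 | methyl 2-[2-formyl-5-(methoxymethoxy)phenoxy]acetate | COCOc1ccc(C=O)c(OCC(=O)OC)c1 | intermediate
11 | methyl 3-hydroxy-6-(methoxymethoxy)-2,3-dihydro-1-benzofuran-2-carboxylate (diastereomer mixture) | COCOc1ccc2c(c1)OC(C(=O)OC)C2O | intermediate
12 | methyl 6-(methoxymethoxy)-1-benzofuran-2-carboxylate | COCOc1ccc2cc(C(=O)OC)oc2c1 | intermediate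
13 | dilithium dianion of 2,12-dimethyltrideca-2,11-diene-6,8-dione (deprotonated at C5 and C7) | [Li+].[Li+].CC(C)=CCC=C([O-])C=C([O-])CCC=C(C)C | intermediate
14 | 1-[6-(methoxymethoxy)-1-benzofuran-2-yl]-9-methyl-2-(3-methylbut-2-en-1-yl)dec-8-ene-1,3,5-trione (racemic, enol tautomer mixture) | COCOc1ccc2cc(C(=O)C(CC=C(C)C)C(=O)CC(=O)CCC=C(C)C)oc2c1 | intermediate
15 | 5-hydroxy-5-[6-(methoxymethoxy)-1-benzofuran-2-yl]-4,6-bis(3-methylbut-2-en-1-yl)cyclohexane-1,3-dione (diastereomer mixture) | COCOc1ccc2cc(C3(O)C(CC=C(C)C)C(=O)CC(=O)C3CC=C(C)C)oc2c1 | intermediate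
16 | 5-[6-(methoxymethoxy)-1-benzofuran-2-yl]-4,6-bis(3-methylbut-2-en-1-yl)cyclohex-4-ene-1,3-dione (racemic) | COCOc1ccc2cc(C3=C(CC=C(C)C)C(=O)CC(=O)C3CC=C(C)C)oc2c1 | intermediate
17 | 5-[6-(methoxymethoxy)-1-benzofuran-2-yl]-4,6-bis(3-methylbut-2-en-1-yl)benzene-1,3-diol (6-O-MOM mulberrofuran V) | COCOc1ccc2cc(-c3c(CC=C(C)C)c(O)cc(O)c3CC=C(C)C)oc2c1 | intermediate
18 | mulberrofuran V | CC(C)=CCc1c(O)cc(O)c(CC=C(C)C)c1-c1cc2ccc(O)cc2o1 | target

**Step count**
Total steps: 7. Longest linear sequence: 5 steps (steps 1, 2, 5, 6, 7; the branch through steps 3, 4, 5, 6, 7 is equally long).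

**Steps most likely to fail**

1. Step 6. Hydroxide may cleave the α-branched dicarbonyl unit by retro-Claisen attack at the aroyl carbonyl. The carbanion at the outer methylene may also add too slowly to the hindered, partly enolized heteroaryl ketone, so that cleavage or O-cyclization outruns ring closure.
Fallback, setting out from 6 and coming back at 18: the ring-C aldol is moved onto a much more electrophilic α-keto ester carbonyl and the benzofuran is built afterwards.
   - Dianion 13, made from 6 as in step 5, is added to excess diethyl oxalate (THF, −78 °C) to give ethyl 10-methyl-3-(3-methylbut-2-en-1-yl)-2,4,6-trioxoundec-9-enoate F1.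
   - NaOEt in EtOH at rt should close and aromatize it, by the same C-to-carbonyl aldol, to ethyl 3,5-dihydroxy-2,6-bis(3-methylbut-2-en-1-yl)benzoate F2.
   - MOMCl and i-Pr2NEt in CH2Cl2 give ethyl 3,5-bis(methoxymethoxy)-2,6-bis(3-methylbut-2-en-1-yl)benzoate F3.
   - LiAlH4 in THF at reflux reduces the hindered ester to [3,5-bis(methoxymethoxy)-2,6-bis(3-methylbut-2-en-1-yl)phenyl]methanol F4.
   - MnO2 in CH2Cl2 gives 3,5-bis(methoxymethoxy)-2,6-bis(3-methylbut-2-en-1-yl)benzaldehyde F5.
   - The Ohira–Bestmann reagent (dimethyl (1-diazo-2-oxopropyl)phosphonate, K2CO3, MeOH) gives 3-ethynyl-1,5-bis(methoxymethoxy)-2,4-bis(3-methylbut-2-en-1-yl)benzene F6.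
   - Sonogashira coupling of F6 with commercial 4-iodobenzene-1,3-diol, followed in the same flask by 5-endo-dig addition of the ortho hydroxyl to the alkyne (PdCl2(PPh3)2, CuI, Et3N, DMF, 60–80 °C), should give 2-[3,5-bis(methoxymethoxy)-2,6-bis(3-methylbut-2-en-1-yl)phenyl]-1-benzofuran-6-ol F7.
   - Removal of the two MOM groups under the conditions of step 7 gives 18.

2. Step 5. The carbanion of 13 is secondary and hindered, so proton transfer from the product, O-acylation or incomplete conversion may prevail over C-acylation.
Fallback, setting out from 12 and coming back at 14: the carbon–carbon bond is made by aldol addition to an aldehyde and the ketone is restored by oxidation.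
   - LiAlH4 (THF, 0 °C) reduces 12 to [6-(methoxymethoxy)-1-benzofuran-2-yl]methanol F8.
   - MnO2 (CH2Cl2) gives 6-(methoxymethoxy)-1-benzofuran-2-carbaldehyde F9.
   - Dianion 13 adds through its outer carbon to F9 (THF, −78 °C) to give 1-hydroxy-1-[6-(methoxymethoxy)-1-benzofuran-2-yl]-9-methyl-2-(3-methylbut-2-en-1-yl)dec-8-ene-3,5-dione F10 as a diastereomer mixture.
   - Dess–Martin periodinane (CH2Cl2, NaHCO3) oxidizes the carbinol to the ketone, which is 14.

3. Step 7. During acetal cleavage the acid may protonate the prenyl double bonds, so that the C3' and C5' hydroxyls add to their ortho prenyl groups (2,2-dimethylchroman formation) or the alkenes are hydrated.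
Fallback, setting out from 12 and coming back at 18: the protecting group is exchanged before any prenyl group is present, for one that falls off under the basic ring-closing conditions.
   - HCl in MeOH converts 12 into methyl 6-hydroxy-1-benzofuran-2-carboxylate F11.
   - TBSCl and imidazole in DMF give methyl 6-[(tert-butyldimethylsilyl)oxy]-1-benzofuran-2-carboxylate F12.
   - Acylation of dianion 13 by F12 as in step 5 gives 1-{6-[(tert-butyldimethylsilyl)oxy]-1-benzofuran-2-yl}-9-methyl-2-(3-methylbut-2-en-1-yl)dec-8-ene-1,3,5-trione F13.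
   - The aqueous methanolic KOH of step 6 should close ring C and cleave the aryl silyl ether in the same operation (Bu4NF buffered with AcOH would finish any remainder), giving 18 without exposure to acid.

**Further compounds**
F1 | step 6 | ethyl 10-methyl-3-(3-methylbut-2-en-1-yl)-2,4,6-trioxoundec-9-enoate | CCOC(=O)C(=O)C(CC=C(C)C)C(=O)CC(=O)CCC=C(C)C
F2 | step 6 | ethyl 3,5-dihydroxy-2,6-bis(3-methylbut-2-en-1-yl)benzoate | CCOC(=O)c1c(CC=C(C)C)c(O)cc(O)c1CC=C(C)C
F3 | step 6 | ethyl 3,5-bis(methoxymethoxy)-2,6-bis(3-methylbut-2-en-1-yl)benzoate | CCOC(=O)c1c(CC=C(C)C)c(OCOC)cc(OCOC)c1CC=C(C)C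
F4 | step 6 | [3,5-bis(methoxymethoxy)-2,6-bis(3-methylbut-2-en-1-yl)phenyl]methanol | OCc1c(CC=C(C)C)c(OCOC)cc(OCOC)c1CC=C(C)C
F5 | step 6 | 3,5-bis(methoxymethoxy)-2,6-bis(3-methylbut-2-en-1-yl)benzaldehyde | O=Cc1c(CC=C(C)C)c(OCOC)cc(OCOC)c1CC=C(C)C
F6 | step 6 | 3-ethynyl-1,5-bis(methoxymethoxy)-2,4-bis(3-methylbut-2-en-1-yl)benzene | C#Cc1c(CC=C(C)C)c(OCOC)cc(OCOC)c1CC=C(C)C
F7 | step 6 | 2-[3,5-bis(methoxymethoxy)-2,6-bis(3-methylbut-2-en-1-yl)phenyl]-1-benzofuran-6-ol | Oc1ccc2cc(-c3c(CC=C(C)C)c(OCOC)cc(OCOC)c3CC=C(C)C)oc2c1
F8 | step 5 | [6-(methoxymethoxy)-1-benzofuran-2-yl]methanol | COCOc1ccc2cc(CO)oc2c1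
F9 | step 5 | 6-(methoxymethoxy)-1-benzofuran-2-carbaldehyde | COCOc1ccc2cc(C=O)oc2c1
F10 | step 5 | 1-hydroxy-1-[6-(methoxymethoxy)-1-benzofuran-2-yl]-9-methyl-2-(3-methylbut-2-en-1-yl)dec-8-ene-3,5-dione (diastereomer mixture) | COCOc1ccc2cc(C(O)C(CC=C(C)C)C(=O)CC(=O)CCC=C(C)C)oc2c1
F11 | step 7 | methyl 6-hydroxy-1-benzofuran-2-carboxylate | COC(=O)c1cc2ccc(O)cc2o1
F12 | step 7 | methyl 6-[(tert-butyldimethylsilyl)oxy]-1-benzofuran-2-carboxylate | COC(=O)c1cc2ccc(O[Si](C)(C)C(C)(C)C)cc2o1
F13 | step 7 | 1-{6-[(tert-butyldimethylsilyl)oxy]-1-benzofuran-2-yl}-9-methyl-2-(3-methylbut-2-en-1-yl)dec-8-ene-1,3,5-trione | CC(C)=CCCC(=O)CC(=O)C(CC=C(C)C)C(=O)c1cc2ccc(O[Si](C)(C)C(C)(C)C)cc2o1
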